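**Remark on the chemistry:** ring A is the dimethoxy ring, ring B the middle ring and ring C the ring that ends as the free acid; in each ring C1 is the carboxyl-bearing carbon. The target has no stereocentre, so no step has a configuration to set.

## The problem

The target is a linear tridepside: three benzoic acid units joined head to tail by two aryl ester bonds (ring A carbonyl to O4 of ring B, ring B carbonyl to O4 of ring C), ending in a free 2-hydroxybenzoic acid on ring C. It has no stereocentre, so the difficulty is regiochemical and chemoselective: which oxygen is acylated, which is methylated and which stays free. Rings B and C are orsellinate units (C1 carboxyl, C2 OH, C4 O-acyl, C6 methyl), and a conventional synthesis must tell the two hydroxyls of each unit apart. Ring A is pentasubstituted (C1 carboxyl between C2 OMe and C6 methyl, C3 OMe, C4 OH, one C–H at C5), so its acid is hindered towards esterification and its substitution pattern must be set without isomer mixtures. The aryl ester links open or migrate under base and under attack by the molecule's own phenoxides, ring A is easily oxidised, and the ring C 2-hydroxy-6-methylbenzoic acid terminus loses CO2 under heat or strong acid. The enabling feature is that in rings B and C the carbon C1 carries methyl on C6 and hydroxyl on C2. In the 2-deoxy form each of these rings therefore has exactly one C–H ortho to its carbonyl, and ring A has none. Both C2–O bonds can thus be made late by carbonyl-directed C–H oxygenation with no choice of site.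

## Retrosynthesis

**18 from 17.** The last bond cut is the benzylic C–O bond of a 4-nitrobenzyl ester on the ring C carboxyl. The acid stays masked to the end for three reasons: it decarboxylates easily, a free acid would become a mixed anhydride in the acylating medium of the key step, and an alkyl benzoate is the directing group for which ortho C–H oxygenation is best established. A benzyl or tert-butyl ester would not survive hot strong acid and a methyl ester could not be removed beside two aryl esters. The 4-nitrobenzyl ester resists acid and oxidant and falls to neutral hydrogenolysis, which only has to spare aryl esters, phenols and methyl ethers.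

**17 from 14.** The two C2–O bonds of rings B and C are cut, giving the dideoxy tridepside 14. The neighbouring choice, cutting the aryl ester bonds first, leads to two orsellinate units with differentiated hydroxyls. Cutting the C–O bonds first removes that problem, because rings B and C of 14 both come from one monohydroxy acid, 1. Compound 14 has two oxygens fewer, no chelated phenol and a single free phenol on ring A. The forward reaction must oxygenate the only ortho C–H of ring C (alkyl ester carbonyl) and of ring B (aryl ester carbonyl). The ring A phenol is left free on purpose, so that the medium converts it into trifluoroacetate 15 before oxidation; the product leaves as tris(trifluoroacetate) 16 and is hydrolysed to 17 at work-up.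

**14 from 13, and 13 from 11 and 6.** The acyl C–O bond between rings A and B is cut, giving the ring A acid 11 (used as acid chloride 12) and the phenol 6; the silyl ether 13 is the coupling product. This bond is cut before the B–C bond so that the two halves are of similar length and the oxidisable ring A enters late. The acid is flanked on both sides, so the forward step needs the acid chloride. The triisopropylsilyl ether on ring A is the group that already controls the synthesis of 11, and buffered fluoride removes it without touching the esters.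

**6 from 5, and 5 from 4 and 2.** The B–C aryl ester bond is cut, returning both halves to 1: the 4-nitrobenzyl ester 2 for ring C and the silyl ether acid 4 (through bis-silylated 3) for ring B. The precursors are monocyclic and the forward reaction is an ordinary carbodiimide esterification of a singly ortho-substituted acid.

**11 from 10, 9, 8 and 7.** The ring A C1–carboxyl bond is cut: 11 arises from aryllithium 10 by carboxylation and 10 from 9 by directed lithiation. Electrophilic substitution on this arene would have to choose between two positions that are each ortho to one oxygen and para to another. Deprotonation is decided by coordination instead: the methoxy group directs, and the bulky, non-coordinating silyl ether blocks its own ortho position. Compound 9 comes from phenol 8, and 8 from commercial 7, whose formyl carbon becomes the C6 methyl.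

## Roads not taken

**Alternative 1:** Ring A is cut at C1–C6 and C3–C4 and built from two acyclic esters. Methyl 4-methoxy-3-oxobutanoate A1 would add through its C2 to methyl (E)-but-2-enoate A2 under an alkoxide base, and the methoxy-bearing carbanion would then close the ring on the ester to give the enolised dione A3 (racemic trans methyl 4-hydroxy-3-methoxy-6-methyl-2-oxocyclohex-3-ene-1-carboxylate). Dehydrogenation would give methyl 2,4-dihydroxy-3-methoxy-6-methylbenzoate A4.
- Merits: every ring A substituent is placed by the connectivity of cheap starting esters, so there is no aromatic regiochemistry to control. In this respect it is safer than the lithiation of 9.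
- Weak points: A3 needs a separate aromatisation. In A4 the hydroxyl to be methylated (C2) is the chelated, less reactive one, so C4 must be protected first, C2 methylated and a doubly ortho-substituted methyl ester saponified.
- Comparison: it solves ring A only and leaves the orsellinate differentiation of rings B and C untouched. The chosen plan reaches the ring A acid 11 in three steps from 7 and removes the differentiation problem on both other rings.

**Alternative 2:** Ring B is cut at C1–C2, C3–C4 and C5–C6. The ynoate A5 (benzyl 2-(benzyloxy)-4-(but-2-ynoyloxy)-6-methylbenzoate) would be cyclotrimerised with two molecules of the siloxyalkyne A6 ((ethynyloxy)triisopropylsilane) by a cationic monovalent rhodium bisphosphine catalyst, giving A7 (benzyl 2-(benzyloxy)-4-{[6-methyl-2,4-bis(triisopropylsilyloxy)benzoyl]oxy}-6-methylbenzoate).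
- Merits: three C–C bonds and a ring form in one step, both ring B oxygens arrive with the alkyne, no oxidant meets an electron-rich arene and no weak directing group is relied on. In these respects it is better than the chosen key step.
- Weak points: a 1:2 cross-trimerisation must beat homotrimerisation of A6 and give one regioisomer. Siloxyalkynes are labile. A5 still needs a classically differentiated orsellinate for ring C. Ring A is not addressed.
- Comparison: both key steps lie beyond precedent. The chosen plan solves rings B and C in one operation from a single commercial acid, with fewer steps and no sensitive alkyne partners.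

**Alternative 3:** The B–C ester C–O bond and ring B bond C1–C6 are cut. Thermolysis of the diketo-dioxinone A8 (6-(2,4-dioxopentyl)-2,2-dimethyl-4H-1,3-dioxin-4-one) would release an acylketene that is trapped by the 4-hydroxyl of benzyl orsellinate A9; aldol condensation between chain C2 and chain C7 and aromatisation would give benzyl lecanorate A10.
- Merits: every event is a precedented reaction type. Ring B arrives unprotected, and its free 4-hydroxyl is more reactive than the two chelated 2-hydroxyls, so ring A can be attached directly and one hydrogenolysis finishes the synthesis. In reliability this road is better than the chosen one.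
- Weak points: A8 needs several steps and is a labile polycarbonyl compound. The acylketene must be captured by a phenol, a poorer nucleophile than an alcohol. A9 is still needed for ring C.
- Comparison: the chosen plan offers one cheap building block for both rings, no polyketide handling and a new late-stage oxygenation of depsides. Its fallback uses the same classical 4-hydroxyl selectivity on which this alternative rests.

Key step: step 10

## Route

Step 1
Reactants: 1 4-hydroxy-2-methylbenzoic acid
Product: 2 4-nitrobenzyl 4-hydroxy-2-methylbenzoate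
Conditions: 4-nitrobenzyl bromide, KHCO3, DMF, 25–40 °C
Reagents that add atoms: 4-nitrobenzyl bromide, O=[N+]([O-])c1ccc(CBr)cc1
Why: Carboxylate O-alkylation (SN2); hydrogen carbonate deprotonates the acid but not the phenol, so only the ester forms.

Step 2
Reactants: 1 4-hydroxy-2-methylbenzoic acid
Product: 4 2-methyl-4-[(triisopropylsilyl)oxy]benzoic acid, via bis-silylated ester 3 (not isolated)
Conditions: i-Pr3SiCl (2.2 equiv), imidazole, DMF, 25 °C; then K2CO3, MeOH/THF/H2O, 25 °C; acidify to pH 3
Reagents that add atoms: chlorotriisopropylsilane, CC(C)[Si](Cl)(C(C)C)C(C)C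
Why: Exhaustive silylation followed by selective solvolysis of the far more labile silyl ester; the hindered aryl silyl ether is kept.

Step 3
Reactants: 4 2-methyl-4-[(triisopropylsilyl)oxy]benzoic acid; 2 4-nitrobenzyl 4-hydroxy-2-methylbenzoate
Product: 5 4-nitrobenzyl 2-methyl-4-({2-methyl-4-[(triisopropylsilyl)oxy]benzoyl}oxy)benzoate
Conditions: EDC·HCl, DMAP, CH2Cl2, 0 to 25 °C
Reagents that add atoms: none
Why: Steglich esterification; the acid has only one ortho substituent, so the acylpyridinium intermediate is readily taken by the phenol of 2.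

Step 4
Reactants: 5 4-nitrobenzyl 2-methyl-4-({2-methyl-4-[(triisopropylsilyl)oxy]benzoyl}oxy)benzoate
Product: 6 4-nitrobenzyl 4-[(4-hydroxy-2-methylbenzoyl)oxy]-2-methylbenzoate
Conditions: Bu4NF, AcOH, THF, 0 °C
Reagents that add atoms: none
Why: Fluoride cleavage of an aryl silyl ether; acetic acid buffers the phenoxide so that the aryl ester and the 4-nitrobenzyl ester are not attacked.

Step 5
Reactants: 7 3-hydroxy-4,5-dimethoxybenzaldehyde
Product: 8 2,3-dimethoxy-5-methylphenol
Conditions: H2 (3 atm), 10% Pd/C, AcOH, cat. HCl, 25–40 °C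
Reagents that add atoms: none
Why: Hydrogenation of the electron-rich aryl aldehyde to the benzylic alcohol and acid-assisted hydrogenolysis of its C–O bond give the methyl group.

Step 6
Reactants: 8 2,3-dimethoxy-5-methylphenol
Product: 9 (2,3-dimethoxy-5-methylphenoxy)triisopropylsilane
Conditions: i-Pr3SiCl, imidazole, DMF, 25 °C
Reagents that add atoms: chlorotriisopropylsilane, CC(C)[Si](Cl)(C(C)C)C(C)C
Why: Standard silylation of a phenol; the bulky group is chosen because it neither coordinates lithium nor allows deprotonation next to itself.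

Step 7
Reactants: 9 (2,3-dimethoxy-5-methylphenoxy)triisopropylsilane
Product: 11 2,3-dimethoxy-6-methyl-4-[(triisopropylsilyl)oxy]benzoic acid, via aryllithium 10 (not isolated)
Conditions: n-BuLi, TMEDA, Et2O, 0 to 25 °C; CO2, −78 to 25 °C; 1 M HCl to pH 3
Reagents that add atoms: carbon dioxide, O=C=O
Why: Directed ortho-metalation; the C3 methoxy group directs lithiation to the C–H between itself and the methyl group, the only other ring C–H is shielded by the silyl ether, and carboxylation of 10 gives the acid.

Step 8
Reactants: 11 2,3-dimethoxy-6-methyl-4-[(triisopropylsilyl)oxy]benzoic acid; 6 4-nitrobenzyl 4-[(4-hydroxy-2-methylbenzoyl)oxy]-2-methylbenzoate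
Product: 13 4-nitrobenzyl 4-{[4-({2,3-dimethoxy-6-methyl-4-[(triisopropylsilyl)oxy]benzoyl}oxy)-2-methylbenzoyl]oxy}-2-methylbenzoate, via acid chloride 12 (not isolated)
Conditions: (COCl)2, cat. DMF, CH2Cl2, 0 to 25 °C, evaporate; then 6, Et3N, DMAP, CH2Cl2, 0 to 25 °C
Reagents that add atoms: none
Why: Acylation of a phenol by an acid chloride with DMAP catalysis; the acid chloride is needed because the carboxyl is flanked by methoxy and methyl, and the silyl ether and both esters are inert to these conditions.

Step 9
Reactants: 13 4-nitrobenzyl 4-{[4-({2,3-dimethoxy-6-methyl-4-[(triisopropylsilyl)oxy]benzoyl}oxy)-2-methylbenzoyl]oxy}-2-methylbenzoate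
Product: 14 4-nitrobenzyl 4-({4-[(4-hydroxy-2,3-dimethoxy-6-methylbenzoyl)oxy]-2-methylbenzoyl}oxy)-2-methylbenzoate
Conditions: Bu4NF, AcOH, THF, 0 °C
Reagents that add atoms: none
Why: Buffered fluoride desilylation as in step 4; the ring A phenol is freed so that the medium of the next step can mask it as an electron-poor ester.

Step 10
Reactants: 14 4-nitrobenzyl 4-({4-[(4-hydroxy-2,3-dimethoxy-6-methylbenzoyl)oxy]-2-methylbenzoyl}oxy)-2-methylbenzoate
Product: 17 4-nitrobenzyl 2-hydroxy-4-({2-hydroxy-4-[(4-hydroxy-2,3-dimethoxy-6-methylbenzoyl)oxy]-6-methylbenzoyl}oxy)-6-methylbenzoate, via ring A trifluoroacetate 15 (not isolated), via tris(trifluoroacetate) 16 (not isolated)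
Conditions: CF3CO2H/(CF3CO)2O (3:1), 25 °C, 30 min; then [RuCl2(p-cymene)]2 (10 mol %), K2S2O8 (5 equiv), 80 °C; then NaHCO3, H2O/THF, 25 °C
Reagents that add atoms: trifluoroacetic acid, OC(=O)C(F)(F)F
Why: Proposed new method: the phenol of 14 is first acylated by (CF3CO)2O to 15, which lowers the electron density of ring A before the oxidant is added. Divalent ruthenium bearing trifluoroacetate ligands binds an ester carbonyl oxygen and cleaves the single ortho C–H bond of that ring by concerted metalation–deprotonation to a five-membered ruthenacycle; K2S2O8 oxidises this to a tetravalent ruthenium trifluoroacetate, and C–O reductive elimination releases the aryl trifluoroacetate, first on ring C (alkyl benzoate carbonyl, the better donor) and then on ring B (aryl benzoate carbonyl), giving 16, which hydrogen carbonate hydrolyses to 17. The closest known reaction type is the ruthenium-catalysed ortho C–H hydroxylation of alkyl benzoates and aryl ketones in this medium, run on one ring with one directing group; new here are the aryl ester as directing group and the twofold use within one depside. No ring is closed and no stereocentre is formed. Site selectivity comes from the substrate: on rings B and C the second ortho position carries methyl, ring A has no hydrogen ortho to its carbonyl, and the five-membered acyl-side metallacycle is favoured over the six-membered one that an ester would need to reach the ring on its oxygen side. Each new phenol is held as its trifluoroacetate and the 4-nitrobenzyl ester is inert to acid and oxidant, so over-oxidation and mixed-anhydride chemistry of a free acid are avoided.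

Step 11
Reactants: 17 4-nitrobenzyl 2-hydroxy-4-({2-hydroxy-4-[(4-hydroxy-2,3-dimethoxy-6-methylbenzoyl)oxy]-6-methylbenzoyl}oxy)-6-methylbenzoate
Product: 18 2-hydroxy-4-({2-hydroxy-4-[(4-hydroxy-2,3-dimethoxy-6-methylbenzoyl)oxy]-6-methylbenzoyl}oxy)-6-methylbenzoic acid (CNP0319613.0)
Conditions: H2 (1 atm), 10% Pd/C, EtOAc/THF, 25 °C; wash with dilute HCl
Reagents that add atoms: none
Why: Hydrogenolysis of the 4-nitrobenzyl ester (nitro reduction and benzylic C–O cleavage) under neutral conditions at room temperature, which spares the aryl esters, phenols and methyl ethers and does not provoke decarboxylation.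

## Compound list

1 | 4-hydroxy-2-methylbenzoic acid | Cc1cc(O)ccc1C(=O)O | starting material
2 | 4-nitrobenzyl 4-hydroxy-2-methylbenzoate | Cc1cc(O)ccc1C(=O)OCc1ccc(cc1)[N+](=O)[O-] | intermediate
3 | triisopropylsilyl 2-methyl-4-[(triisopropylsilyl)oxy]benzoate | Cc1cc(O[Si](C(C)C)(C(C)C)C(C)C)ccc1C(=O)O[Si](C(C)C)(C(C)C)C(C)C | intermediate
4 | 2-methyl-4-[(triisopropylsilyl)oxy]benzoic acid | Cc1cc(O[Si](C(C)C)(C(C)C)C(C)C)ccc1C(=O)O | intermediate
5 | 4-nitrobenzyl 2-methyl-4-({2-methyl-4-[(triisopropylsilyl)oxy]benzoyl}oxy)benzoate | Cc1cc(O[Si](C(C)C)(C(C)C)C(C)C)ccc1C(=O)Oc1ccc(C(=O)OCc2ccc(cc2)[N+](=O)[O-])c(C)c1 | intermediate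
6 | 4-nitrobenzyl 4-[(4-hydroxy-2-methylbenzoyl)oxy]-2-methylbenzoate | Cc1cc(O)ccc1C(=O)Oc1ccc(C(=O)OCc2ccc(cc2)[N+](=O)[O-])c(C)c1 | intermediate
7 | 3-hydroxy-4,5-dimethoxybenzaldehyde | COc1cc(C=O)cc(O)c1OC | starting material
8 | 2,3-dimethoxy-5-methylphenol | COc1cc(C)cc(O)c1OC | intermediate
9 | (2,3-dimethoxy-5-methylphenoxy)triisopropylsilane | COc1cc(C)cc(O[Si](C(C)C)(C(C)C)C(C)C)c1OC | intermediate
10 | {2,3-dimethoxy-6-methyl-4-[(triisopropylsilyl)oxy]phenyl}lithium | [Li]c1c(C)cc(O[Si](C(C)C)(C(C)C)C(C)C)c(OC)c1OC | intermediate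
11 | 2,3-dimethoxy-6-methyl-4-[(triisopropylsilyl)oxy]benzoic acid | COc1c(O[Si](C(C)C)(C(C)C)C(C)C)cc(C)c(C(=O)O)c1OC | intermediate
12 | 2,3-dimethoxy-6-methyl-4-[(triisopropylsilyl)oxy]benzoyl chloride | COc1c(O[Si](C(C)C)(C(C)C)C(C)C)cc(C)c(C(=O)Cl)c1OC | intermediate
13 | 4-nitrobenzyl 4-{[4-({2,3-dimethoxy-6-methyl-4-[(triisopropylsilyl)oxy]benzoyl}oxy)-2-methylbenzoyl]oxy}-2-methylbenzoate | COc1c(O[Si](C(C)C)(C(C)C)C(C)C)cc(C)c(C(=O)Oc2ccc(C(=O)Oc3ccc(C(=O)OCc4ccc(cc4)[N+](=O)[O-])c(C)c3)c(C)c2)c1OC | intermediate
14 | 4-nitrobenzyl 4-({4-[(4-hydroxy-2,3-dimethoxy-6-methylbenzoyl)oxy]-2-methylbenzoyl}oxy)-2-methylbenzoate | COc1c(O)cc(C)c(C(=O)Oc2ccc(C(=O)Oc3ccc(C(=O)OCc4ccc(cc4)[N+](=O)[O-])c(C)c3)c(C)c2)c1OC | intermediate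
15 | 4-nitrobenzyl 4-{[4-({2,3-dimethoxy-6-methyl-4-[(trifluoroacetyl)oxy]benzoyl}oxy)-2-methylbenzoyl]oxy}-2-methylbenzoate | COc1c(OC(=O)C(F)(F)F)cc(C)c(C(=O)Oc2ccc(C(=O)Oc3ccc(C(=O)OCc4ccc(cc4)[N+](=O)[O-])c(C)c3)c(C)c2)c1OC | intermediate
16 | 4-nitrobenzyl 4-{[4-({2,3-dimethoxy-6-methyl-4-[(trifluoroacetyl)oxy]benzoyl}oxy)-2-methyl-6-[(trifluoroacetyl)oxy]benzoyl]oxy}-2-methyl-6-[(trifluoroacetyl)oxy]benzoate | COc1c(OC(=O)C(F)(F)F)cc(C)c(C(=O)Oc2cc(C)c(C(=O)Oc3cc(C)c(C(=O)OCc4ccc(cc4)[N+](=O)[O-])c(OC(=O)C(F)(F)F)c3)c(OC(=O)C(F)(F)F)c2)c1OC | intermediate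
17 | 4-nitrobenzyl 2-hydroxy-4-({2-hydroxy-4-[(4-hydroxy-2,3-dimethoxy-6-methylbenzoyl)oxy]-6-methylbenzoyl}oxy)-6-methylbenzoate | COc1c(O)cc(C)c(C(=O)Oc2cc(C)c(C(=O)Oc3cc(C)c(C(=O)OCc4ccc(cc4)[N+](=O)[O-])c(O)c3)c(O)c2)c1OC | intermediate
18 | 2-hydroxy-4-({2-hydroxy-4-[(4-hydroxy-2,3-dimethoxy-6-methylbenzoyl)oxy]-6-methylbenzoyl}oxy)-6-methylbenzoic acid (CNP0319613.0) | COc1c(O)cc(C)c(C(=O)Oc2cc(C)c(C(=O)Oc3cc(C)c(C(=O)O)c(O)c3)c(O)c2)c1OC | target

## Step count and least certain steps

Total: 11 steps. Longest linear sequence: 7 steps (7 to 18 through steps 5, 6, 7, 8, 9, 10 and 11; the branches from 1 are equally long).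

**Step 10 (key step, proposed new method).** The most likely failure is that cyclometalation on ring B does not occur, because the aryl ester carbonyl is a weak donor and weakens further once ring C carries a trifluoroacetate, so the reaction stops after one oxygenation. The second risk is oxidative degradation of ring A by persulfate despite its trifluoroacetylation. The fallback uses known chemistry: the oxygens are installed on the monomer, where the directing group is an alkyl benzoate, and the depside is then assembled through the more reactive 4-hydroxyl of an orsellinate. It sets out from 2 (and uses 12 from step 8) and returns at 17.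
- Compound 2 under the conditions of step 10 should give 4-nitrobenzyl 2,4-dihydroxy-6-methylbenzoate F1.
- One portion of F1 is silylated (t-BuMe2SiOTf, 2,6-lutidine) to 4-nitrobenzyl 2,4-bis[(tert-butyldimethylsilyl)oxy]-6-methylbenzoate F2.
- F2 is hydrogenolysed (H2, 10% Pd/C) to 2,4-bis[(tert-butyldimethylsilyl)oxy]-6-methylbenzoic acid F3, which (COCl)2 converts into 2,4-bis[(tert-butyldimethylsilyl)oxy]-6-methylbenzoyl chloride F4.
- F4 acylates the 4-hydroxyl of a second portion of F1 (Et3N, DMAP; the 2-hydroxyl is held in a hydrogen bond to the ester carbonyl) to give 4-nitrobenzyl 4-({2,4-bis[(tert-butyldimethylsilyl)oxy]-6-methylbenzoyl}oxy)-2-hydroxy-6-methylbenzoate F5.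
- Bu4NF/AcOH then gives 4-nitrobenzyl 4-[(2,4-dihydroxy-6-methylbenzoyl)oxy]-2-hydroxy-6-methylbenzoate F6.
- Acylation of F6 by 12 at its one non-chelated hydroxyl gives 4-nitrobenzyl 4-{[4-({2,3-dimethoxy-6-methyl-4-[(triisopropylsilyl)oxy]benzoyl}oxy)-2-hydroxy-6-methylbenzoyl]oxy}-2-hydroxy-6-methylbenzoate F7, and Bu4NF/AcOH gives 17.

**Step 7.** Lithiation may be slow or may take place at the benzylic methyl or next to the silyl ether (followed by silyl migration from oxygen to carbon), giving the wrong carboxylation site. The fallback replaces coordination-directed deprotonation by electrophilic substitution para to a free hydroxyl. It sets out from 8 and returns at 10. Bromination of 8 (Bu4NBr3, CH2Cl2/MeOH) should give 4-bromo-2,3-dimethoxy-5-methylphenol F8. Silylation (i-Pr3SiCl, imidazole) gives (4-bromo-2,3-dimethoxy-5-methylphenoxy)triisopropylsilane F9. Bromine–lithium exchange (n-BuLi, THF, −78 °C) gives the same aryllithium 10, which CO2 converts into 11.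

**Step 8.** Acylation by the doubly ortho-substituted acid chloride may be slower than acyl transfer between molecules of 6, whose phenoxide can attack the aryl ester of another molecule and scramble the depside. The fallback forms the A–B bond on a nucleophile without an internal aryl ester and joins ring C afterwards. It sets out from 1 and 12 and returns at 13. Alkylation of 1 (benzyl bromide, KHCO3, DMF) gives benzyl 4-hydroxy-2-methylbenzoate F10. Its sodium phenoxide (NaH, THF) is acylated by 12 to benzyl 4-({2,3-dimethoxy-6-methyl-4-[(triisopropylsilyl)oxy]benzoyl}oxy)-2-methylbenzoate F11. Hydrogenolysis (H2, 10% Pd/C) gives 4-({2,3-dimethoxy-6-methyl-4-[(triisopropylsilyl)oxy]benzoyl}oxy)-2-methylbenzoic acid F12, and Steglich esterification with 2 (EDC·HCl, DMAP) gives 13.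

**Step 9.** The liberated ring A phenoxide or basic fluoride may cause acyl migration along the depside or loss of the 4-nitrobenzyl ester. The fallback removes the silyl group before any ester is present and masks the phenol transiently during the coupling, replacing steps 8 and 9. It sets out from 11 and returns at 14. Desilylation of 11 (Bu4NF, THF) gives 4-hydroxy-2,3-dimethoxy-6-methylbenzoic acid F13. (CF3CO)2O in toluene converts F13 into 2,3-dimethoxy-6-methyl-4-[(trifluoroacetyl)oxy]benzoic trifluoroacetic anhydride F14, which acylates 6 to give 15. Aqueous NaHCO3 hydrolyses 15 to 14; alternatively 15 is taken directly into step 10.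

## Further compounds

F1 | step 10 | 4-nitrobenzyl 2,4-dihydroxy-6-methylbenzoate | Cc1cc(O)cc(O)c1C(=O)OCc1ccc(cc1)[N+](=O)[O-]
F2 | step 10 | 4-nitrobenzyl 2,4-bis[(tert-butyldimethylsilyl)oxy]-6-methylbenzoate | Cc1cc(O[Si](C)(C)C(C)(C)C)cc(O[Si](C)(C)C(C)(C)C)c1C(=O)OCc1ccc(cc1)[N+](=O)[O-]
F3 | step 10 | 2,4-bis[(tert-butyldimethylsilyl)oxy]-6-methylbenzoic acid | Cc1cc(O[Si](C)(C)C(C)(C)C)cc(O[Si](C)(C)C(C)(C)C)c1C(=O)O
F4 | step 10 | 2,4-bis[(tert-butyldimethylsilyl)oxy]-6-methylbenzoyl chloride | Cc1cc(O[Si](C)(C)C(C)(C)C)cc(O[Si](C)(C)C(C)(C)C)c1C(=O)Cl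
F5 | step 10 | 4-nitrobenzyl 4-({2,4-bis[(tert-butyldimethylsilyl)oxy]-6-methylbenzoyl}oxy)-2-hydroxy-6-methylbenzoate | Cc1cc(O[Si](C)(C)C(C)(C)C)cc(O[Si](C)(C)C(C)(C)C)c1C(=O)Oc1cc(C)c(C(=O)OCc2ccc(cc2)[N+](=O)[O-])c(O)c1
F6 | step 10 | 4-nitrobenzyl 4-[(2,4-dihydroxy-6-methylbenzoyl)oxy]-2-hydroxy-6-methylbenzoate | Cc1cc(O)cc(O)c1C(=O)Oc1cc(C)c(C(=O)OCc2ccc(cc2)[N+](=O)[O-])c(O)c1
F7 | step 10 | 4-nitrobenzyl 4-{[4-({2,3-dimethoxy-6-methyl-4-[(triisopropylsilyl)oxy]benzoyl}oxy)-2-hydroxy-6-methylbenzoyl]oxy}-2-hydroxy-6-methylbenzoate | COc1c(O[Si](C(C)C)(C(C)C)C(C)C)cc(C)c(C(=O)Oc2cc(C)c(C(=O)Oc3cc(C)c(C(=O)OCc4ccc(cc4)[N+](=O)[O-])c(O)c3)c(O)c2)c1OC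
F8 | step 7 | 4-bromo-2,3-dimethoxy-5-methylphenol | COc1c(Br)c(C)cc(O)c1OC
F9 | step 7 | (4-bromo-2,3-dimethoxy-5-methylphenoxy)triisopropylsilane | COc1c(Br)c(C)cc(O[Si](C(C)C)(C(C)C)C(C)C)c1OC
F10 | step 8 | benzyl 4-hydroxy-2-methylbenzoate | Cc1cc(O)ccc1C(=O)OCc1ccccc1
F11 | step 8 | benzyl 4-({2,3-dimethoxy-6-methyl-4-[(triisopropylsilyl)oxy]benzoyl}oxy)-2-methylbenzoate | COc1c(O[Si](C(C)C)(C(C)C)C(C)C)cc(C)c(C(=O)Oc2ccc(C(=O)OCc3ccccc3)c(C)c2)c1OC
F12 | step 8 | 4-({2,3-dimethoxy-6-methyl-4-[(triisopropylsilyl)oxy]benzoyl}oxy)-2-methylbenzoic acid | COc1c(O[Si](C(C)C)(C(C)C)C(C)C)cc(C)c(C(=O)Oc2ccc(C(=O)O)c(C)c2)c1OC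
F13 | step 9 | 4-hydroxy-2,3-dimethoxy-6-methylbenzoic acid | COc1c(O)cc(C)c(C(=O)O)c1OC
F14 | step 9 | 2,3-dimethoxy-6-methyl-4-[(trifluoroacetyl)oxy]benzoic trifluoroacetic anhydride | COc1c(OC(=O)C(F)(F)F)cc(C)c(C(=O)OC(=O)C(F)(F)F)c1OC
A1 | alternative 1 | methyl 4-methoxy-3-oxobutanoate | COCC(=O)CC(=O)OC
A2 | alternative 1 | methyl (E)-but-2-enoate | C/C=C/C(=O)OC
A3 | alternative 1 | racemic trans methyl 4-hydroxy-3-methoxy-6-methyl-2-oxocyclohex-3-ene-1-carboxylate (one enantiomer drawn) | C[C@@H]1CC(O)=C(OC)C(=O)[C@H]1C(=O)OC
A4 | alternative 1 | methyl 2,4-dihydroxy-3-methoxy-6-methylbenzoate | COC(=O)c1c(C)cc(O)c(OC)c1O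
A5 | alternative 2 | benzyl 2-(benzyloxy)-4-(but-2-ynoyloxy)-6-methylbenzoate | CC#CC(=O)Oc1cc(C)c(C(=O)OCc2ccccc2)c(OCc2ccccc2)c1
A6 | alternative 2 | (ethynyloxy)triisopropylsilane | C#CO[Si](C(C)C)(C(C)C)C(C)C
A7 | alternative 2 | benzyl 2-(benzyloxy)-4-{[6-methyl-2,4-bis(triisopropylsilyloxy)benzoyl]oxy}-6-methylbenzoate | Cc1cc(O[Si](C(C)C)(C(C)C)C(C)C)cc(O[Si](C(C)C)(C(C)C)C(C)C)c1C(=O)Oc1cc(C)c(C(=O)OCc2ccccc2)c(OCc2ccccc2)c1
A8 | alternative 3 | 6-(2,4-dioxopentyl)-2,2-dimethyl-4H-1,3-dioxin-4-one | CC(=O)CC(=O)CC1=CC(=O)OC(C)(C)O1
A9 | alternative 3 | benzyl 2,4-dihydroxy-6-methylbenzoate (benzyl orsellinate) | Cc1cc(O)cc(O)c1C(=O)OCc1ccccc1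
A10 | alternative 3 | benzyl 4-[(2,4-dihydroxy-6-methylbenzoyl)oxy]-2-hydroxy-6-methylbenzoate (benzyl lecanorate) | Cc1cc(O)cc(O)c1C(=O)Oc1cc(C)c(C(=O)OCc2ccccc2)c(O)c1
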